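**Assumptions (one line each)**
- The target is drawn as the free bis(hydrogen sulfate); I assume it is isolated as the disodium salt.
- α/β descriptors refer to the standard decalin drawing (C10 on top, ring A left), in which the target has H10′ α, Me9′ β, CH2Ar α, Me8′ α, Me4′ β, chain at C4′ α, H5 β, Me9 β, chain at C9 α and Me8 β.
- Unit 1 (avarane-type half) is primed; unit 2 (second decalin, Δ1(10)) is unprimed.

## Retrosynthetic overview
1. The only bond joining the two decalins, C4′–CH2 of the CH2CH2 bridge, is made by a Cu-catalysed anti-SN2′ coupling of a unit-2 primary Grignard with a unit-1 tetrasubstituted cyclic allylic phosphate. This forms the C4′ quaternary centre and the Δ5′(6′) alkene together (new step).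
2. Unit 1: the allylic phosphate comes from a tetrasubstituted enone made by intramolecular aldol condensation (ring A′ closed last). That enone comes from a cyclohexanone made by two conjugate additions to a 4-Me-4-ArCH2-cyclohexadienone (Stork–Danheiser alkylations set C9′).
3. Unit 2: a Johnson–Claisen of an allylic alcohol sets the C9 quaternary centre, the Δ1(10) alkene and both bridge carbons. The alcohol comes from an aldol-condensation enone (ring B closed) made on 4,4-dimethylcyclohexenone, which is ring A and sets C5 by asymmetric 1,4-addition.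
4. The arene is carried as its dimethyl ether to the end: CAN gives the quinone, dithionite gives the hydroquinone, then bis-sulfation.

Ring order: unit 1 ring B′ is carried in from 3 (steps 2–7) and ring A′ is closed in step 8; unit 2 ring A is carried in from 20 and ring B is closed in step 17.

## Route

**Step 1**
Reactants: 1 (2,5-dimethoxybenzyl alcohol)
Product: 2 (2,5-dimethoxybenzyl bromide)
Conditions: PBr3, Et2O, 0 °C
Reagents that add atoms: PBr3, BrP(Br)Br
Why: Alcohol-to-bromide conversion gives the benzylic electrophile; no stereocentres are involved.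

**Step 2**
Reactants: 3 (3-ethoxycyclohex-2-en-1-one), 2
Product: 4 (6-(2,5-dimethoxybenzyl)-3-ethoxycyclohex-2-enone, racemic)
Conditions: LDA, THF, –78 °C, then 2, –78 → 0 °C
Reagents that add atoms: none (the benzyl group comes from 2)
Why: Stork–Danheiser α′-alkylation of the vinylogous-ester enolate; the stereocentre formed is destroyed in step 5.

**Step 3**
Reactants: 4
Product: 5 (6-(2,5-dimethoxybenzyl)-3-ethoxy-6-methylcyclohex-2-enone, racemic)
Conditions: LDA, THF, –78 °C, then MeI, HMPA, –78 → 0 °C
Reagents that add atoms: MeI, CI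
Why: A second enolate alkylation makes the C9′ quaternary centre; its configuration is irrelevant because the dienone in step 5 is achiral.

**Step 4**
Reactants: 5
Product: 6 (4-(2,5-dimethoxybenzyl)-4-methylcyclohex-2-en-1-one, racemic)
Conditions: LiAlH4, THF, 0 °C; then 1 M HCl, THF, rt
Reagents that add atoms: water, O (supplies the carbonyl oxygen)
Why: Stork–Danheiser reductive transposition converts the vinylogous ester into the 4,4-disubstituted enone.

**Step 5**
Reactants: 6
Product: 7 (4-(2,5-dimethoxybenzyl)-4-methylcyclohexa-2,5-dien-1-one, achiral, prochiral at C4)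
Conditions: IBX·MPO complex, DMSO, 65 °C
Reagents that add atoms: none
Why: Nicolaou IBX dehydrogenation gives the cross-conjugated dienone, which has two enantiotopic enone arms.

**Step 6**
Reactants: 7, 8 (2-(3-chloropropyl)-2-methyl-1,3-dioxolane, used as its Grignard)
Product: 9 (enone: 5-(4-(2-methyl-1,3-dioxolan-2-yl)propyl)-4-Me-4-ArCH2-cyclohex-2-enone, with the chain β at C10′, Me9′ β and CH2Ar α)
Conditions: 8 + Mg, THF, 50 °C (Grignard); then CuBr·SMe2 (5 mol%), Josiphos-type ligand (6 mol%), t-BuOMe, –78 °C
Reagents that add atoms: none (the chain comes from 8)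
Why: Cu-catalysed desymmetrising asymmetric 1,4-addition; the chiral ligand selects the enantiotopic arm, and the chain adds anti to the larger CH2Ar group, so it ends up cis to Me9′ (β) and H10′ is α. The ligand enantiomer is chosen to give the configuration drawn.

**Step 7**
Reactants: 9
Product: 10 (ketone: 3-methyl-cyclohexanone with Me8′ α, Me9′ β, CH2Ar α, C10′ chain β, ketal intact)
Conditions: MeLi + CuI (Me2CuLi), TMSCl, Et2O, –78 → 0 °C; then aq. NH4Cl
Reagents that add atoms: MeLi, C[Li]
Why: Diastereoselective cuprate 1,4-addition at C8′ occurs axially, anti to the axial Me9′ (β), which places Me8′ α, trans to Me9′ and cis to CH2Ar.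

**Step 8**
Reactants: 10
Product: 11 (tetrasubstituted enone: C6′=O, Δ4′(5′), Me4′, H10′ α, Me9′ β, CH2Ar α, Me8′ α)
Conditions: TsOH·H2O (0.3 equiv), benzene, reflux, Dean–Stark
Reagents that add atoms: none
Why: Ketal hydrolysis followed by intramolecular aldol condensation closes ring A′ (C5′ enol onto the C4′ methyl ketone); thermodynamic control favours the fused enone over the bridged aldol, and all stereocentres are untouched.

**Step 9**
Reactants: 11
Product: 12 (allylic alcohol, C6′-OH α)
Conditions: NaBH4, CeCl3·7H2O, MeOH, –40 °C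
Reagents that add atoms: none
Why: Luche 1,2-reduction; hydride enters from the β face because the α face at C6′ is shielded by the axial Me8′ (1,3-diaxial), giving the α-alcohol (assumption, checked by NOE).

**Step 10**
Reactants: 12
Product: 13 (C6′ p-nitrobenzoate, β)
Conditions: p-O2NC6H4CO2H, PPh3, DIAD, THF, 0 °C → rt
Reagents that add atoms: p-nitrobenzoic acid, OC(=O)c1ccc(cc1)[N+](=O)[O-]
Why: Mitsunobu SN2 inversion moves the oxygen to the β face, which sets up anti attack from the α face in step 23.

**Step 11**
Reactants: 13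
Product: 14 (allylic alcohol, C6′-OH β)
Conditions: K2CO3, MeOH, rt
Reagents that add atoms: none
Why: Methanolysis of the ester with retention at carbon.

**Step 12**
Reactants: 14
Product: 15 (C6′-β diethyl phosphate)
Conditions: n-BuLi, THF, –78 °C; then (EtO)2P(O)Cl, –78 °C → rt
Reagents that add atoms: diethyl chlorophosphate, CCOP(=O)(Cl)OCC
Why: O-Phosphorylation of the lithium alkoxide gives the leaving group needed for SN2′.

**Step 13**
Reactants: 16 (α-acetyl-γ-butyrolactone)
Product: 17 (α-acetyl-α-methyl-γ-butyrolactone)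
Conditions: K2CO3, MeI, acetone, reflux
Reagents that add atoms: MeI, CI
Why: C-Alkylation of the 1,3-dicarbonyl enolate.

**Step 14**
Reactants: 17
Product: 18 (5-bromo-3-methylpentan-2-one, racemic)
Conditions: 48% aq. HBr, reflux
Reagents that add atoms: HBr, Br
Why: Bromide opens the lactone and the resulting β-keto acid decarboxylates.

**Step 15**
Reactants: 18
Product: 19 (2-(4-bromobutan-2-yl)-2-methyl-1,3-dioxolane, racemic)
Conditions: ethylene glycol, TsOH, benzene, reflux, Dean–Stark
Reagents that add atoms: ethylene glycol, OCCO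
Why: Ketalisation masks the methyl ketone so a Grignard can be made.

**Step 16**
Reactants: 20 (4,4-dimethylcyclohex-2-en-1-one), 19 (as its Grignard)
Product: 21 (3-substituted 4,4-dimethylcyclohexanone, C5 set; C8 is an epimeric mixture)
Conditions: 19 + Mg, THF (Grignard); CuBr·SMe2 (5 mol%), Josiphos-type ligand (6 mol%), t-BuOMe, –78 °C
Reagents that add atoms: none (the chain comes from 19)
Why: Cu-catalysed asymmetric Grignard 1,4-addition sets C5 (ligand enantiomer chosen to give the configuration drawn); the remote C8 epimers converge in step 17.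

**Step 17**
Reactants: 21
Product: 22 (enone: Δ9(10)-1-one, H5 β, Me8 β)
Conditions: TsOH·H2O, benzene, reflux, Dean–Stark
Reagents that add atoms: none
Why: Ketal removal and intramolecular aldol condensation close ring B through a chair-like transition state with Me8 equatorial, which gives C5–C4 and Me8 diequatorial (trans, C4 α / Me8 β). This C8 selectivity is an assumption (≥4:1, epimers separable); the α-carbon C8 equilibrates through its enol so both chain epimers converge.

**Step 18**
Reactants: 22
Product: 23 (allylic alcohol, C1-OH α)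
Conditions: NaBH4, CeCl3·7H2O, MeOH, 0 °C
Reagents that add atoms: none
Why: Luche reduction by axial β-hydride attack gives the equatorial α-alcohol, which the Claisen needs to deliver the chain to the α face; the minor β epimer is recycled by MnO2 oxidation.

**Step 19**
Reactants: 23
Product: 24 (ethyl ester: C9 quaternary with Me β and CH2CO2Et α, Δ1(10), H5 β, Me8 β)
Conditions: MeC(OEt)3 (10 equiv), EtCO2H (5 mol%), 140 °C, sealed tube
Reagents that add atoms: triethyl orthoacetate, CC(OCC)(OCC)OCC
Why: Johnson–Claisen [3,3] rearrangement is suprafacial, so the new C9–CH2 bond forms on the same (α) face as the C1–O bond and anti to Me8, making the C9 quaternary centre and moving the alkene to C10=C1.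

**Step 20**
Reactants: 24
Product: 25 (primary alcohol, C9–CH2CH2OH)
Conditions: LiAlH4, Et2O, 0 °C
Reagents that add atoms: none
Why: Ester reduction; the trisubstituted alkene is untouched.

**Step 21**
Reactants: 25
Product: 26 (primary iodide, C9–CH2CH2I)
Conditions: I2, PPh3, imidazole, CH2Cl2, 0 °C → rt
Reagents that add atoms: I2, II
Why: Appel iodination of a primary alcohol with a γ-quaternary centre.

**Step 22**
Reactants: 26
Product: 27 (Grignard reagent, C9–CH2CH2MgI)
Conditions: Mg turnings, 1,2-dibromoethane (cat.), THF, 40 °C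
Reagents that add atoms: Mg, [Mg]
Why: Oxidative insertion of Mg into the primary C–I bond; the alkene and stereocentres are inert.

**Step 23**
Reactants: 15, 27
Product: 28 (tetra-ring dimethyl ether of the target, fully stereodefined)
Conditions: CuBr·SMe2 (20 mol%), THF, –78 → –20 °C, 27 (3 equiv) added to 15
Reagents that add atoms: none (the chain comes from 27)
Why: Proposed new method: Cu-catalysed anti-SN2′ coupling of an unactivated primary alkyl-MgX (γ-quaternary, carrying the whole unit-2 half) with a cyclic allylic phosphate whose alkene is tetrasubstituted and whose γ-carbon is next to a ring-fusion carbon; mechanistically, the Cu(I)-alkyl coordinates the C4′=C5′ alkene anti to the β C6′–OP bond, oxidative addition gives a σ-allyl-Cu(III) at the more substituted γ-terminus C4′, and reductive elimination forms the quaternary C–C bond with net anti delivery from the α face (Me4′ β, chain α) while the alkene moves to C5′=C6′; the closest known reaction is Cu-catalysed anti-SN2′ of Grignard reagents on γ,γ-disubstituted allylic phosphates that forms quaternary stereocentres.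

**Step 24**
Reactants: 28
Product: 29 (2-substituted 1,4-benzoquinone)
Conditions: CAN (2.5 equiv), MeCN/H2O 4:1, 0 °C, 10 min
Reagents that add atoms: water, O
Why: Ce(IV) oxidative demethylation converts the 1,4-dimethoxyarene to the p-quinone under conditions where the trisubstituted alkenes survive.

**Step 25**
Reactants: 29
Product: 30 (hydroquinone)
Conditions: Na2S2O4, THF/H2O, rt, argon
Reagents that add atoms: none
Why: Dithionite reduces the quinone to the hydroquinone; no stereocentre is affected.

**Step 26**
Reactants: 30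
Product: 31 (target, isolated as the disodium salt)
Conditions: SO3·pyridine (3 equiv), pyridine, 0 °C → rt; then aq. NaHCO3 and Na+ exchange
Reagents that add atoms: sulfur trioxide–pyridine, O=S(=O)=O (with c1ccncc1)
Why: O-Sulfation of both phenols under the mild, buffered conditions the acid-sensitive alkenes need.

## Compound list
1 | 2,5-dimethoxybenzyl alcohol | OCc1cc(OC)ccc1OC | starting material
2 | 2,5-dimethoxybenzyl bromide | BrCc1cc(OC)ccc1OC | intermediate
3 | 3-ethoxycyclohex-2-en-1-one | CCOC1=CC(=O)CCC1 | starting material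
4 | 6-(2,5-dimethoxybenzyl)-3-ethoxycyclohex-2-enone (racemic) | CCOC1=CC(=O)C(Cc2cc(OC)ccc2OC)CC1 | intermediate
5 | 6-(2,5-dimethoxybenzyl)-3-ethoxy-6-methylcyclohex-2-enone (racemic) | CCOC1=CC(=O)C(C)(Cc2cc(OC)ccc2OC)CC1 | intermediate
6 | 4-(2,5-dimethoxybenzyl)-4-methylcyclohex-2-enone (racemic) | O=C1C=CC(C)(Cc2cc(OC)ccc2OC)CC1 | intermediate
7 | 4-(2,5-dimethoxybenzyl)-4-methylcyclohexa-2,5-dienone | CC1(Cc2cc(OC)ccc2OC)C=CC(=O)C=C1 | intermediate
8 | 2-(3-chloropropyl)-2-methyl-1,3-dioxolane | CC1(CCCCl)OCCO1 | starting material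
9 | enone from desymmetrising 1,4-addition | O=C1C=C[C@@](C)(Cc2cc(OC)ccc2OC)[C@H](CCCC3(C)OCCO3)C1 | intermediate
10 | ketone after methyl 1,4-addition | C[C@@H]1CC(=O)C[C@@H](CCCC2(C)OCCO2)[C@]1(C)Cc1cc(OC)ccc1OC | intermediate
11 | bicyclic Δ4′-6′-enone | C[C@@H]1CC(=O)C2=C(C)CCC[C@H]2[C@]1(C)Cc1cc(OC)ccc1OC | intermediate
12 | C6′-α allylic alcohol | C[C@@H]1C[C@H](O)C2=C(C)CCC[C@H]2[C@]1(C)Cc1cc(OC)ccc1OC | intermediate
13 | C6′-β p-nitrobenzoate | C[C@@H]1C[C@@H](OC(=O)c3ccc([N+](=O)[O-])cc3)C2=C(C)CCC[C@H]2[C@]1(C)Cc1cc(OC)ccc1OC | intermediate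
14 | C6′-β allylic alcohol | C[C@@H]1C[C@@H](O)C2=C(C)CCC[C@H]2[C@]1(C)Cc1cc(OC)ccc1OC | intermediate
15 | C6′-β diethyl phosphate | C[C@@H]1C[C@@H](OP(=O)(OCC)OCC)C2=C(C)CCC[C@H]2[C@]1(C)Cc1cc(OC)ccc1OC | intermediate
16 | α-acetyl-γ-butyrolactone | CC(=O)C1CCOC1=O | starting material
17 | α-acetyl-α-methyl-γ-butyrolactone | CC(=O)C1(C)CCOC1=O | intermediate
18 | 5-bromo-3-methylpentan-2-one (racemic) | CC(=O)C(C)CCBr | intermediate
19 | 2-(4-bromobutan-2-yl)-2-methyl-1,3-dioxolane (racemic) | CC1(C(C)CCBr)OCCO1 | intermediate
20 | 4,4-dimethylcyclohex-2-en-1-one | CC1(C)C=CC(=O)CC1 | starting material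
21 | 4,4-dimethyl-3-(ketal-chain)cyclohexanone (C5 defined; C8 epimer mixture, unspecified) | O=C1CCC(C)(C)[C@@H](CCC(C)C2(C)OCCO2)C1 | intermediate
22 | Δ9(10)-1-one, H5 β, Me8 β | O=C1CCC(C)(C)[C@H]2CC[C@H](C)C(C)=C12 | intermediate
23 | C1-α allylic alcohol | O[C@H]1CCC(C)(C)[C@H]2CC[C@H](C)C(C)=C12 | intermediate
24 | ethyl ester (Claisen product) | CCOC(=O)C[C@@]1(C)C2=CCCC(C)(C)[C@H]2CC[C@@H]1C | intermediate
25 | primary alcohol | OCC[C@@]1(C)C2=CCCC(C)(C)[C@H]2CC[C@@H]1C | intermediate
26 | primary iodide | ICC[C@@]1(C)C2=CCCC(C)(C)[C@H]2CC[C@@H]1C | intermediate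
27 | Grignard reagent | I[Mg]CC[C@@]1(C)C2=CCCC(C)(C)[C@H]2CC[C@@H]1C | intermediate
28 | dimethyl ether of target | C[C@@H]1CC=C2[C@@H](CCC[C@@]2(C)CC[C@@]2(C)C3=CCCC(C)(C)[C@H]3CC[C@@H]2C)[C@]1(C)Cc1cc(OC)ccc1OC | intermediate
29 | quinone | C[C@@H]1CC=C2[C@@H](CCC[C@@]2(C)CC[C@@]2(C)C3=CCCC(C)(C)[C@H]3CC[C@@H]2C)[C@]1(C)CC1=CC(=O)C=CC1=O | intermediate
30 | hydroquinone | C[C@@H]1CC=C2[C@@H](CCC[C@@]2(C)CC[C@@]2(C)C3=CCCC(C)(C)[C@H]3CC[C@@H]2C)[C@]1(C)Cc1cc(O)ccc1O | intermediate
31 | target (bis-sulfate) | C[C@@H]1CC=C2[C@@H](CCC[C@@]2(C)CC[C@@]2(C)C3=CCCC(C)(C)[C@H]3CC[C@@H]2C)[C@]1(C)Cc1cc(OS(=O)(=O)O)ccc1OS(=O)(=O)O | target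

## Totals
- Total steps: 26.
- Longest linear sequence: 16 steps (1 → 2 → 4 → 5 → 6 → 7 → 9 → 10 → 11 → 12 → 13 → 14 → 15 → 28 → 29 → 30 → 31, i.e. steps 1–12 then 23–26); the unit-2 branch is 10 steps to 27.

## Three steps most likely to fail
1. **Step 23 (the proposed new step).** The SN2′ may give α-attack at C6′, Grignard attack at P, or the wrong face.
   Fallback (known chemistry): add 27 (CuI, TMSCl) in 1,4-fashion to enone 11. Trap the regiodefined C5′/C6′ enolate as the enol triflate with Comins' reagent, then reduce with Pd(OAc)2/PPh3/HCO2H to give 28. This sets C4′ by conjugate-addition facial selectivity instead.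
2. **Step 6.** Enantio- and diastereoselective desymmetrising addition of a primary Grignard to the dienone may be poor.
   Fallback: start from enantiopure 3-ethoxy-5-methylcyclohex-2-enone, obtained by chiral-HPLC separation of the racemic vinylogous ether. Use the trans-alkylations (ArCH2Br, then MeI), LiAlH4/HCl, and a racemic Cu-catalysed 1,4-addition of 8's Grignard to reach 10 directly, skipping steps 5–7.
3. **Step 24.** CAN could attack the two trisubstituted alkenes.
   Fallback: cleave the aryl methyl ethers by nucleophilic SN2 demethylation (NaSEt, DMF, 120 °C, argon) to give hydroquinone 30 directly, skipping step 25.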